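**Retrosynthetic overview**

1. Numbering: lactone O1, C2(=O), C3, C4, C5, exocyclic carbon C6, carbinol carbon C1'. The route rests on one feature: iodine on C6 lies on the C4 side of the C5=C6 bond (the hindered E arrangement), and the C4 bromide can be derived from a C4 oxygen. A silicon atom hung on that oxygen can reach only the C6–H bond on the same side, closing a five-membered C4–O–Si–C6=C5 ring.
2. C6–I ⇒ C6–Si (ipso iodination with retention); C4–Br ⇒ C4–OH (bromoiminium exchange on the vinylogous acid); C6–Si ⇒ C6–H plus O–Si–H (tethered dehydrogenative silylation).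
3. 5-Methylene tetronic acid ⇒ Dieckmann closure (C3–C4 bond) of the enol ester of methyl pyruvate with (R)-3-silyloxyhexanoic acid; C1' ⇒ asymmetric hydrogenation of methyl 3-oxohexanoate.
4. Ring order: lactone ring (step 5), then the temporary oxasilole ring (step 7), which is opened again in step 8.

Key step: step 7

Remark: compounds 10 and 11 are vinylogous silyl esters; it is assumed that they are handled under argon and carried forward crude. TBS = tert-butyldimethylsilyl.

**Route**

Step 1
Reactants: 1 methyl 3-oxohexanoate
Product: 2 methyl (3R)-3-hydroxyhexanoate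
Conditions: H2 (50 atm), RuCl2[(R)-BINAP] (cat.), MeOH, 50 °C
Reagents that add atoms: none
Why: Noyori asymmetric hydrogenation of a β-keto ester, in which the (R)-BINAP ligand dictates the face of the chelated ketone that is reduced and should give the (R)-3-hydroxy ester, setting C1'.

Step 2
Reactants: 2 methyl (3R)-3-hydroxyhexanoate
Product: 3 methyl (3R)-3-(tert-butyldimethylsilyloxy)hexanoate
Conditions: TBSCl, imidazole, DMF, rt
Reagents that add atoms: tert-butyldimethylsilyl chloride, CC(C)(C)[Si](C)(C)Cl
Why: Standard silyl ether formation protects the secondary alcohol for the enolate, acylation and halogenation steps without touching the stereocentre.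

Step 3
Reactants: 3 methyl (3R)-3-(tert-butyldimethylsilyloxy)hexanoate
Product: 4 (3R)-3-(tert-butyldimethylsilyloxy)hexanoic acid
Conditions: LiOH, THF/MeOH/H2O, 0 °C to rt; then 1 M HCl to pH 3, 0 °C
Reagents that add atoms: lithium hydroxide, [Li+].[OH-]
Why: Mild saponification of a methyl ester under conditions at which the β-silyloxy group should neither eliminate nor be cleaved, with careful cold acidification to keep the silyl ether.

Step 4
Reactants: 4 (3R)-3-(tert-butyldimethylsilyloxy)hexanoic acid; 5 methyl pyruvate
Product: 7 methyl 2-{[(3R)-3-(tert-butyldimethylsilyloxy)hexanoyl]oxy}prop-2-enoate, via (3R)-3-(tert-butyldimethylsilyloxy)hexanoyl chloride 6 (not isolated)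
Conditions: 1-chloro-N,N,2-trimethylprop-1-en-1-amine, CH2Cl2, 0 °C to rt; then 5, Et3N, DMAP (cat.), CH2Cl2, −20 °C to rt
Reagents that add atoms: none
Why: Neutral acid chloride formation followed by O-acylation of the amine-generated enolate of methyl pyruvate is the usual entry to 2-acyloxyacrylates, and acylpyridinium transfer favours O- over C-acylation.

Step 5
Reactants: 7 methyl 2-{[(3R)-3-(tert-butyldimethylsilyloxy)hexanoyl]oxy}prop-2-enoate
Product: 8 3-[(1R)-1-(tert-butyldimethylsilyloxy)butyl]-4-hydroxy-5-methylidenefuran-2(5H)-one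
Conditions: LiN(SiMe3)2 (2.2 equiv), THF, −78 to −20 °C; then cold 0.5 M HCl
Reagents that add atoms: none
Why: Dieckmann condensation in which the ester enolate at the acyl α-carbon attacks the neighbouring methyl ester (5-exo-trig, C3–C4 bond) and the product is drained as its stabilised tetronate, the low temperature keeping silanolate elimination and acrylate oligomerisation slow while the non-enolisable C1' is untouched.

Step 6
Reactants: 8 3-[(1R)-1-(tert-butyldimethylsilyloxy)butyl]-4-hydroxy-5-methylidenefuran-2(5H)-one; 9 chlorodiisopropylsilane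
Product: 10 3-[(1R)-1-(tert-butyldimethylsilyloxy)butyl]-4-(diisopropylsilyloxy)-5-methylidenefuran-2(5H)-one
Conditions: Et3N, DMAP (cat.), CH2Cl2, 0 °C; pentane, filtration under Ar, used crude
Reagents that add atoms: none
Why: O-Silylation of the tetronate at O4 gives the conjugated 4-silyloxybutenolide, the thermodynamically preferred silyl tautomer, and the isopropyl groups slow hydrolysis of this vinylogous silyl ester.

Step 7
Reactants: 10 3-[(1R)-1-(tert-butyldimethylsilyloxy)butyl]-4-(diisopropylsilyloxy)-5-methylidenefuran-2(5H)-one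
Product: 11 furanone-fused 2,2-diisopropyl-1,2-oxasilole (ring C4–O–Si–C6=C5 fused to the lactone along C4–C5) bearing the (1R)-1-(tert-butyldimethylsilyloxy)butyl group at C3
Conditions: [Ir(cod)OMe]2 (2 mol%), 3,4,7,8-tetramethyl-1,10-phenanthroline (5 mol%), norbornene (2 equiv), THF, 80 °C, Ar; used crude
Reagents that add atoms: none
Why: Proposed new method: oxidative addition of the Si–H bond of 10 to the iridium–phenanthroline catalyst holds the metal next to the exocyclic alkene, which inserts into the Ir–Si bond with silicon going to C6 and iridium to C5 (direct cleavage of the cis C6–H bond at the silyl-iridium centre would lead to the same product), and β-hydride elimination from C6 followed by hydrogen transfer to norbornene releases alkenylsilane 11. The closest known reaction types are the iridium-catalysed dehydrogenative silylation of aryl and alkyl C–H bonds directed by (hydrido)silyl ethers with norbornene as acceptor, which gives benzoxasiloles and oxasilolanes, and the 5-endo intramolecular hydrosilylation of allylic hydrosilyl ethers; new here are a vinylic C–H bond of an enol lactone as the site and a vinylogous silyl ester as the anchor. The oxasilole ring C4–O–Si–C6=C5 closes in the 5-endo-trig mode through the new Si–C6 bond. No stereocentre is formed, and the C5=C6 geometry is fixed by the tether, because a five-membered ring can hold silicon only on the C4 side. The step needs dehydrogenative silylation to win over plain hydrosilylation to the saturated oxasilolane and over transfer hydrogenation of the methylene group, which the excess of strained norbornene and the slow C–H reductive elimination at fully substituted C5 should secure; the sp3 C–H bonds of the side chain are hindered and far less reactive than the vinylic one.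

Step 8
Reactants: 11 furanone-fused 2,2-diisopropyl-1,2-oxasilole
Product: 13 (5E)-3-[(1R)-1-(tert-butyldimethylsilyloxy)butyl]-4-hydroxy-5-(iodomethylidene)furan-2(5H)-one, via O4-(succinimidosilyl) iodomethylidene tetronate 12 (not isolated)
Conditions: NIS (1.05 equiv), (CF3)2CHOH/CH2Cl2, 0 °C, dark; then aq. Na2S2O3, pH 2–3 work-up
Reagents that add atoms: N-iodosuccinimide, O=C1CCC(=O)N1I
Why: Ipso iododesilylation of an alkenylsilane, in which iodine adds to C6 to give a C5 cation stabilised by O1 and the β-silicon, the C6–Si bond turns by the shorter path into overlap and leaves to succinimide so that iodine replaces silicon with retention (E), and the silyl ester left on O4 is hydrolysed on work-up, the thiosulfate wash also returning any reversibly iodinated C3.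

Step 9
Reactants: 13 (5E)-3-[(1R)-1-(tert-butyldimethylsilyloxy)butyl]-4-hydroxy-5-(iodomethylidene)furan-2(5H)-one
Product: 14 (5E)-4-bromo-3-[(1R)-1-(tert-butyldimethylsilyloxy)butyl]-5-(iodomethylidene)furan-2(5H)-one
Conditions: (COBr)2, DMF, CH2Cl2, 0 °C, dark
Reagents that add atoms: oxalyl bromide, BrC(=O)C(=O)Br
Why: Vilsmeier-type exchange in which the bromoiminium salt activates O4 and bromide enters at C4 by addition–elimination, the standard conversion of tetronic acids into 4-bromofuranones, run cold, dark and short to spare the silyl ether and the E geometry.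

Step 10
Reactants: 14 (5E)-4-bromo-3-[(1R)-1-(tert-butyldimethylsilyloxy)butyl]-5-(iodomethylidene)furan-2(5H)-one
Product: 15 (5E)-4-bromo-3-[(1R)-1-hydroxybutyl]-5-(iodomethylidene)furan-2(5H)-one
Conditions: aq. HF, MeCN, 0 °C to rt, dark
Reagents that add atoms: none
Why: Acidic fluoride cleavage of the silyl ether avoids base and strong nucleophiles, which would attack the bromo(iodomethylidene)butenolide, and leaves the C1' configuration intact.

**Compound list**

1 | methyl 3-oxohexanoate | CCCC(=O)CC(=O)OC | starting material
2 | methyl (3R)-3-hydroxyhexanoate | CCC[C@@H](O)CC(=O)OC | intermediate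
3 | methyl (3R)-3-(tert-butyldimethylsilyloxy)hexanoate | CCC[C@@H](O[Si](C)(C)C(C)(C)C)CC(=O)OC | intermediate
4 | (3R)-3-(tert-butyldimethylsilyloxy)hexanoic acid | CCC[C@@H](O[Si](C)(C)C(C)(C)C)CC(=O)O | intermediate
5 | methyl pyruvate | CC(=O)C(=O)OC | starting material
6 | (3R)-3-(tert-butyldimethylsilyloxy)hexanoyl chloride (not isolated) | CCC[C@@H](O[Si](C)(C)C(C)(C)C)CC(=O)Cl | intermediate
7 | methyl 2-{[(3R)-3-(tert-butyldimethylsilyloxy)hexanoyl]oxy}prop-2-enoate | CCC[C@@H](O[Si](C)(C)C(C)(C)C)CC(=O)OC(=C)C(=O)OC | intermediate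
8 | 3-[(1R)-1-(tert-butyldimethylsilyloxy)butyl]-4-hydroxy-5-methylidenefuran-2(5H)-one | CCC[C@@H](O[Si](C)(C)C(C)(C)C)C1=C(O)C(=C)OC1=O | intermediate
9 | chlorodiisopropylsilane | CC(C)[SiH](Cl)C(C)C | starting material
10 | 3-[(1R)-1-(tert-butyldimethylsilyloxy)butyl]-4-(diisopropylsilyloxy)-5-methylidenefuran-2(5H)-one | CCC[C@@H](O[Si](C)(C)C(C)(C)C)C1=C(O[SiH](C(C)C)C(C)C)C(=C)OC1=O | intermediate
11 | furanone-fused 2,2-diisopropyl-1,2-oxasilole (C4–O–Si–C6=C5 ring) with the (1R)-1-(tert-butyldimethylsilyloxy)butyl group at C3 | CCC[C@@H](O[Si](C)(C)C(C)(C)C)C1=C2O[Si](C(C)C)(C(C)C)C=C2OC1=O | intermediate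
12 | (5E)-3-[(1R)-1-(tert-butyldimethylsilyloxy)butyl]-4-{[(2,5-dioxopyrrolidin-1-yl)diisopropylsilyl]oxy}-5-(iodomethylidene)furan-2(5H)-one (not isolated) | CCC[C@@H](O[Si](C)(C)C(C)(C)C)C1=C(O[Si](C(C)C)(C(C)C)N2C(=O)CCC2=O)/C(=C\I)OC1=O | intermediate
13 | (5E)-3-[(1R)-1-(tert-butyldimethylsilyloxy)butyl]-4-hydroxy-5-(iodomethylidene)furan-2(5H)-one | CCC[C@@H](O[Si](C)(C)C(C)(C)C)C1=C(O)/C(=C\I)OC1=O | intermediate
14 | (5E)-4-bromo-3-[(1R)-1-(tert-butyldimethylsilyloxy)butyl]-5-(iodomethylidene)furan-2(5H)-one | CCC[C@@H](O[Si](C)(C)C(C)(C)C)C1=C(Br)/C(=C\I)OC1=O | intermediate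
15 | (5E)-4-bromo-3-[(1R)-1-hydroxybutyl]-5-(iodomethylidene)furan-2(5H)-one | CCC[C@@H](O)C1=C(Br)/C(=C\I)OC1=O | target

**Totals**

Total step count: 10. Longest linear sequence: 10 steps (1 to 15).

**Steps most likely to fail**

Step 7. The Si–H bond may add across the exocyclic alkene without loss of hydrogen, the methylene group may be reduced by transfer hydrogenation, or the labile O–Si anchor may be lost before the C–H bond is cleaved. Fallback from 8, returning at 14, by known chemistry: the vinylogous acid 8 is converted with oxalyl bromide–DMF into 4-bromo-3-[(1R)-1-(tert-butyldimethylsilyloxy)butyl]-5-methylidenefuran-2(5H)-one F1. Addition of ICl across the enol-lactone alkene (CH2Cl2, −78 °C) should give the 5-chloro-5-(iodomethyl) adduct F2, and loss of HCl with Et3N the iodomethylidene compound, expected mainly as the less hindered (5Z)-isomer F3. Irradiation (365 nm, CH2Cl2) equilibrates the C5=C6 geometry; the (5E)-isomer 14 is separated by chromatography and the Z material is irradiated again. Stereocontrol at C5=C6 is given up in exchange for halogenation–dehydrohalogenation and photoisomerisation, both established for halomethylidene butenolides.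

Step 8. Electrophilic iodine may attack the nucleophilic C3 of the silyl dienol ether or of the liberated tetronic acid instead of C6, or the alkenylsilane may be protodesilylated by the acidic alcohol. Fallback from 11, returning at 14: the O–Si bond of 11 is hydrolysed (THF, pH 7 buffer) to the ring-opened silanol (5E)-3-[(1R)-1-(tert-butyldimethylsilyloxy)butyl]-4-hydroxy-5-{[hydroxydi(propan-2-yl)silyl]methylidene}furan-2(5H)-one F4. The C4 hydroxyl is exchanged for bromide first (oxalyl bromide–DMF, silanol restored on aqueous work-up) to give the 4-bromo alkenylsilanol F5, which no longer has a nucleophilic C3. Fluoride-assisted iododesilylation of F5 (NIS, AgF, MeCN, 0 °C, dark) should then give 14 with retention.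

Step 5. Methoxide or amide may cleave the activated enol ester, or the acrylate may oligomerise by conjugate addition, in competition with ring closure. Fallback from 4, returning at 8: methyl oxirane-2-carboxylate is opened at C3 with PhSeH (from (PhSe)2 and NaBH4, EtOH) to methyl 2-hydroxy-3-(phenylselanyl)propanoate F6. Esterification with acid 4 (DCC, DMAP, CH2Cl2) gives the saturated diester methyl 2-{[(3R)-3-(tert-butyldimethylsilyloxy)hexanoyl]oxy}-3-(phenylselanyl)propanoate F7, a mixture at the new centre, which is destroyed later. Dieckmann condensation (LiN(SiMe3)2, THF, −78 °C) gives 3-[(1R)-1-(tert-butyldimethylsilyloxy)butyl]-4-hydroxy-5-[(phenylselanyl)methyl]furan-2(5H)-one F8. Oxidation (H2O2, CH2Cl2, 0 °C) and syn-elimination of the selenoxide then unveil the exocyclic methylene of 8.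

**Further compounds**

F1 | step 7 | 4-bromo-3-[(1R)-1-(tert-butyldimethylsilyloxy)butyl]-5-methylidenefuran-2(5H)-one | CCC[C@@H](O[Si](C)(C)C(C)(C)C)C1=C(Br)C(=C)OC1=O
F2 | step 7 | 4-bromo-3-[(1R)-1-(tert-butyldimethylsilyloxy)butyl]-5-chloro-5-(iodomethyl)furan-2(5H)-one (mixture at C5) | CCC[C@@H](O[Si](C)(C)C(C)(C)C)C1=C(Br)C(Cl)(CI)OC1=O
F3 | step 7 | (5Z)-4-bromo-3-[(1R)-1-(tert-butyldimethylsilyloxy)butyl]-5-(iodomethylidene)furan-2(5H)-one | CCC[C@@H](O[Si](C)(C)C(C)(C)C)C1=C(Br)/C(=C/I)OC1=O
F4 | step 8 | (5E)-3-[(1R)-1-(tert-butyldimethylsilyloxy)butyl]-4-hydroxy-5-{[hydroxydi(propan-2-yl)silyl]methylidene}furan-2(5H)-one | CCC[C@@H](O[Si](C)(C)C(C)(C)C)C1=C(O)/C(=C\[Si](O)(C(C)C)C(C)C)OC1=O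
F5 | step 8 | (5E)-4-bromo-3-[(1R)-1-(tert-butyldimethylsilyloxy)butyl]-5-{[hydroxydi(propan-2-yl)silyl]methylidene}furan-2(5H)-one | CCC[C@@H](O[Si](C)(C)C(C)(C)C)C1=C(Br)/C(=C\[Si](O)(C(C)C)C(C)C)OC1=O
F6 | step 5 | methyl 2-hydroxy-3-(phenylselanyl)propanoate (racemic) | COC(=O)C(O)C[Se]c1ccccc1
F7 | step 5 | methyl 2-{[(3R)-3-(tert-butyldimethylsilyloxy)hexanoyl]oxy}-3-(phenylselanyl)propanoate (mixture at C2 of the propanoate) | CCC[C@@H](O[Si](C)(C)C(C)(C)C)CC(=O)OC(C[Se]c1ccccc1)C(=O)OC
F8 | step 5 | 3-[(1R)-1-(tert-butyldimethylsilyloxy)butyl]-4-hydroxy-5-[(phenylselanyl)methyl]furan-2(5H)-one (mixture at C5) | CCC[C@@H](O[Si](C)(C)C(C)(C)C)C1=C(O)C(C[Se]c2ccccc2)OC1=O
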